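Ring B is a cyclohexene whose only double bond, the tetrasubstituted C8=C9 (drimane numbering), is a Diels–Alder retron. The decalin is therefore unravelled to an acyclic precursor: diene C7=C8–C9=C10, dienophile C5=C6 activated by a temporary formyl group on C6, both joined by the C1–C4 chain with its gem-dimethyl carbon. One imidazolidinone-catalysed intramolecular cycloaddition forms the ring-fusion bond C5–C10 together with C6–C7, closes rings A and B, sets both ring stereocentres and places the olefin. The formyl group is then excised, and the side chain is completed by alkyne carboalumination and Negishi coupling with a Roche-ester-derived vinyl iodide carrying the third stereocentre.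

Key step: step 7

Remark: the decalin is numbered as a drimane (ring A C1–C5 and C10, ring B C5–C10, C11 the first side-chain carbon). The facial sense of the imidazolidinone is assigned from the accepted iminium shielding model.

Step 1
Reactants: 1 2,2-dimethylpent-4-enal; 2 diethyl {2-[methoxy(methyl)amino]-2-oxoethyl}phosphonate
Product: 4 (2E)-N-methoxy-N,4,4-trimethylhepta-2,6-dienamide, via sodium phosphonate anion 3 (not isolated)
Conditions: NaH, THF, 0 °C → rt
Reagents that add atoms: none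
Why: Horner–Wadsworth–Emmons olefination of a non-enolisable neopentyl aldehyde with a stabilised phosphonate anion, which should give the E enamide.

Step 2
Reactants: 5 but-2-yn-1-ol; 6 isopropenylmagnesium bromide
Product: 8 (2Z)-3-iodo-2-(prop-1-en-2-yl)but-2-en-1-ol, via magnesium chelate 7 (not isolated)
Conditions: 6 (3 equiv), CuI (10 mol %), THF, reflux; then I2, THF, −78 → 0 °C
Reagents that add atoms: iodine, II
Why: Alkoxide-directed anti-carbomagnesiation of a propargylic alcohol (Duboudin–Fallis type) puts the isopropenyl group on the carbon next to CH2O and magnesium on the distal carbon in a five-membered chelate, so iodinolysis with retention should leave iodine cis to CH2OH and the methyl group cis to the isopropenyl group.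

Step 3
Reactants: 8 (2Z)-3-iodo-2-(prop-1-en-2-yl)but-2-en-1-ol
Product: 9 (2Z)-1-bromo-3-iodo-2-(prop-1-en-2-yl)but-2-ene
Conditions: CBr4, PPh3, CH2Cl2, 0 °C
Reagents that add atoms: carbon tetrabromide, BrC(Br)(Br)Br
Why: Appel reaction at a primary allylic alcohol (SN2 on the alkoxyphosphonium ion) under neutral conditions, which should leave the alkene geometry and the vinyl iodide untouched.

Step 4
Reactants: 9 (2Z)-1-bromo-3-iodo-2-(prop-1-en-2-yl)but-2-ene; 10 trimethyl(prop-1-yn-1-yl)silane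
Product: 12 [(5E)-6-iodo-5-(prop-1-en-2-yl)hept-5-en-1-yn-1-yl]trimethylsilane, via lithiated silylpropyne 11 (not isolated)
Conditions: 10, n-BuLi, THF, −78 → −20 °C; then 9, −78 °C
Reagents that add atoms: none
Why: SN2 alkylation of a silyl-capped propargyllithium by the primary allylic bromide, where the silyl group directs propargyl rather than allenyl bonding and the delocalised anion is too weakly basic to exchange with the vinyl iodide.

Step 5
Reactants: 4 (2E)-N-methoxy-N,4,4-trimethylhepta-2,6-dienamide; 12 [(5E)-6-iodo-5-(prop-1-en-2-yl)hept-5-en-1-yn-1-yl]trimethylsilane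
Product: 14 (2E,8E)-N-methoxy-N,4,4,8-tetramethyl-9-(prop-1-en-2-yl)-13-(trimethylsilyl)trideca-2,8-dien-12-ynamide, via alkyl-9-BBN borane 13 (not isolated)
Conditions: 9-BBN, THF, 0 °C → rt; then 12, Pd(dppf)Cl2 (5 mol %), AsPh3, Cs2CO3, DMF/H2O, rt → 50 °C
Reagents that add atoms: none
Why: B-alkyl Suzuki–Miyaura coupling in which 9-BBN hydroborates only the terminal alkene of 4 (the conjugated enamide next to the quaternary carbon is inert) and the alkylborane replaces iodine with retention of the tetrasubstituted alkene geometry.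

Step 6
Reactants: 14 (2E,8E)-N-methoxy-N,4,4,8-tetramethyl-9-(prop-1-en-2-yl)-13-(trimethylsilyl)trideca-2,8-dien-12-ynamide
Product: 15 (2E,8E)-4,4,8-trimethyl-9-(prop-1-en-2-yl)-13-(trimethylsilyl)trideca-2,8-dien-12-ynal
Conditions: i-Bu2AlH, THF, −78 °C; aq. potassium sodium tartrate
Reagents that add atoms: none
Why: Weinreb amide reduction, in which the chelated tetrahedral aluminium intermediate survives until work-up and should release the E enal without over-reduction.

Step 7
Reactants: 15 (2E,8E)-4,4,8-trimethyl-9-(prop-1-en-2-yl)-13-(trimethylsilyl)trideca-2,8-dien-12-ynal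
Product: 17 (1S,4aS,8aS)-3,4a,8,8-tetramethyl-4-[4-(trimethylsilyl)but-3-yn-1-yl]-1,2,4a,5,6,7,8,8a-octahydronaphthalene-1-carbaldehyde, via iminium ion 16 (not isolated)
Conditions: (2S,5S)-5-benzyl-2-tert-butyl-3-methylimidazolidin-4-one·CF3CO2H (20 mol %), CH3CN with 2 vol % H2O, 0 °C → rt
Reagents that add atoms: none
Why: The secondary amine condenses with enal 15 to the E iminium ion 16, whose lowered LUMO engages the C7=C8–C9=C10 diene in a concerted, asynchronous type 1 intramolecular Diels–Alder reaction (closest known type: the imidazolidinone-catalysed intramolecular Diels–Alder reaction of trienals), after which hydrolysis releases 17 and the amine. Ring A closes in the fused mode through the four-carbon C1–C4 tether as C5–C10 forms, and ring B closes as the [4+2] cyclohexene as C6–C7 forms, the new double bond appearing at C8=C9. C5 is set by the catalyst, whose benzyl group covers the Re face of the iminium β-carbon so that C10 should add to the Si face (5S). C10 is set relative to C5 by the endo transition state, which with the E dienophile and the tether on the outside position of C10 gives the trans ring fusion (10S, methyl anti to H5); C6 follows from the E enal geometry and is erased in step 8. The step needs endo over exo, one enantioface and a cisoid geometry of a hindered, twisted diene; the defined C9=C10 geometry (methyl inside, tether outside), the gem-dimethyl group at C4 (Thorpe–Ingold folding) and the pairing of an electron-rich tetra-alkyl diene with a cationic dienophile are what secure these.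

Step 8
Reactants: 17 (1S,4aS,8aS)-3,4a,8,8-tetramethyl-4-[4-(trimethylsilyl)but-3-yn-1-yl]-1,2,4a,5,6,7,8,8a-octahydronaphthalene-1-carbaldehyde
Product: 18 trimethyl{4-[(4aS,8aS)-2,5,5,8a-tetramethyl-3,4,4a,5,6,7,8,8a-octahydronaphthalen-1-yl]but-1-yn-1-yl}silane
Conditions: RhCl(PPh3)3 (1.1 equiv), toluene, reflux
Reagents that add atoms: none
Why: Tsuji–Wilkinson decarbonylation (formyl C–H oxidative addition, CO migration to the metal, C–H reductive elimination) should turn C6 into CH2 without touching C5, C10, the tetrasubstituted alkene or the silyl-capped alkyne.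

Step 9
Reactants: 18 trimethyl{4-[(4aS,8aS)-2,5,5,8a-tetramethyl-3,4,4a,5,6,7,8,8a-octahydronaphthalen-1-yl]but-1-yn-1-yl}silane
Product: 19 (4aS,8aS)-4-(but-3-yn-1-yl)-3,4a,8,8-tetramethyl-1,2,4a,5,6,7,8,8a-octahydronaphthalene
Conditions: K2CO3, MeOH, rt
Reagents that add atoms: none
Why: Methoxide-mediated protodesilylation of an alkynylsilane, which should free the terminal alkyne and affect nothing else in a hydrocarbon substrate.

Step 10
Reactants: 20 methyl (2S)-3-hydroxy-2-methylpropanoate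
Product: 21 methyl (2S)-3-[(tert-butyldimethylsilyl)oxy]-2-methylpropanoate
Conditions: TBSCl, imidazole, CH2Cl2, rt
Reagents that add atoms: tert-butyldimethylsilyl chloride, CC(C)(C)[Si](C)(C)Cl
Why: Standard silylation of the primary alcohol of the Roche ester, whose stereocentre is bought and not affected.

Step 11
Reactants: 21 methyl (2S)-3-[(tert-butyldimethylsilyl)oxy]-2-methylpropanoate
Product: 22 (2S)-3-[(tert-butyldimethylsilyl)oxy]-2-methylpropanal
Conditions: i-Bu2AlH, CH2Cl2, −78 °C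
Reagents that add atoms: none
Why: Partial ester reduction that stops at the aluminium hemiacetal at −78 °C, so the aldehyde should form on work-up with the α-stereocentre intact.

Step 12
Reactants: 22 (2S)-3-[(tert-butyldimethylsilyl)oxy]-2-methylpropanal
Product: 23 tert-butyl{[(2R,3E)-4-iodo-2-methylbut-3-en-1-yl]oxy}dimethylsilane
Conditions: CrCl2, CHI3, THF, 0 °C → rt
Reagents that add atoms: iodoform, IC(I)I
Why: Takai olefination, in which the geminal dichromium reagent adds to the aldehyde and eliminates to the E vinyl iodide under non-basic conditions that should not epimerise the α-stereocentre.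

Step 13
Reactants: 19 (4aS,8aS)-4-(but-3-yn-1-yl)-3,4a,8,8-tetramethyl-1,2,4a,5,6,7,8,8a-octahydronaphthalene; 23 tert-butyl{[(2R,3E)-4-iodo-2-methylbut-3-en-1-yl]oxy}dimethylsilane
Product: 25 tert-butyl({(2R,3E,5E)-2,6-dimethyl-8-[(4aS,8aS)-2,5,5,8a-tetramethyl-3,4,4a,5,6,7,8,8a-octahydronaphthalen-1-yl]octa-3,5-dien-1-yl}oxy)dimethylsilane, via alkenylalane 24 (not isolated)
Conditions: AlMe3 (3 equiv), Cp2ZrCl2 (0.25 equiv), CH2Cl2, 0 °C → rt; then 23, Pd(PPh3)4 (5 mol %), ZnCl2 (1 equiv), THF, rt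
Reagents that add atoms: trimethylaluminium, C[Al](C)C
Why: Negishi Cp2ZrCl2-catalysed methylalumination adds CH3 and Al syn with Al on the terminal carbon to give the E alkenylalane, which should cross-couple with 23 under Pd(PPh3)4/ZnCl2 with retention at both alkenes and without base near the allylic stereocentre.

Step 14
Reactants: 25 tert-butyl({(2R,3E,5E)-2,6-dimethyl-8-[(4aS,8aS)-2,5,5,8a-tetramethyl-3,4,4a,5,6,7,8,8a-octahydronaphthalen-1-yl]octa-3,5-dien-1-yl}oxy)dimethylsilane
Product: 26 (2R,3E,5E)-2,6-dimethyl-8-[(4aS,8aS)-2,5,5,8a-tetramethyl-3,4,4a,5,6,7,8,8a-octahydronaphthalen-1-yl]octa-3,5-dien-1-ol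
Conditions: TBAF, THF, 0 °C → rt
Reagents that add atoms: none
Why: Fluoride cleavage of a primary silyl ether, to which the hydrocarbon polyene is inert.

Step 15
Reactants: 26 (2R,3E,5E)-2,6-dimethyl-8-[(4aS,8aS)-2,5,5,8a-tetramethyl-3,4,4a,5,6,7,8,8a-octahydronaphthalen-1-yl]octa-3,5-dien-1-ol
Product: 28 (2R,3E,5E)-2,6-dimethyl-8-[(4aS,8aS)-2,5,5,8a-tetramethyl-3,4,4a,5,6,7,8,8a-octahydronaphthalen-1-yl]octa-3,5-dienoic acid, via aldehyde 27 (not isolated)
Conditions: TEMPO (10 mol %), PhI(OAc)2, CH2Cl2, rt; then NaClO2, NaH2PO4, 2-methylbut-2-ene, t-BuOH/H2O, 0 °C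
Reagents that add atoms: sodium chlorite, [Na+].[O-]Cl=O
Why: Oxoammonium oxidation to the aldehyde followed at once by Pinnick oxidation, both without base, so the α-stereocentre (allylic to the diene) and the skipped position of the diene relative to the carboxyl group should be preserved.

Compound list
1 | 2,2-dimethylpent-4-enal | C=CCC(C)(C)C=O | starting material
2 | diethyl {2-[methoxy(methyl)amino]-2-oxoethyl}phosphonate | CCOP(=O)(OCC)CC(=O)N(C)OC | starting material
3 | sodium salt of the α-carbanion of 2 | CCOP(=O)(OCC)[CH-]C(=O)N(C)OC.[Na+] | intermediate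
4 | (2E)-N-methoxy-N,4,4-trimethylhepta-2,6-dienamide | C=CCC(C)(C)/C=C/C(=O)N(C)OC | intermediate
5 | but-2-yn-1-ol | CC#CCO | starting material
6 | isopropenylmagnesium bromide | C=C(C)[Mg]Br | starting material
7 | 3-methyl-4-(prop-1-en-2-yl)-2,5-dihydro-1,2-oxamagnesole (cyclic alkenylmagnesium alkoxide) | CC1=C(C(C)=C)CO[Mg]1 | intermediate
8 | (2Z)-3-iodo-2-(prop-1-en-2-yl)but-2-en-1-ol (iodine cis to CH2OH) | OC/C(C(C)=C)=C(/C)I | intermediate
9 | (2Z)-1-bromo-3-iodo-2-(prop-1-en-2-yl)but-2-ene | BrC/C(C(C)=C)=C(/C)I | intermediate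
10 | trimethyl(prop-1-yn-1-yl)silane | CC#C[Si](C)(C)C | starting material
11 | [3-(trimethylsilyl)prop-2-yn-1-yl]lithium | [Li]CC#C[Si](C)(C)C | intermediate
12 | [(5E)-6-iodo-5-(prop-1-en-2-yl)hept-5-en-1-yn-1-yl]trimethylsilane (iodine cis to the butynyl chain) | C[Si](C)(C)C#CCC/C(C(C)=C)=C(/C)I | intermediate
13 | (2E)-7-(9-borabicyclo[3.3.1]nonan-9-yl)-N-methoxy-N,4,4-trimethylhept-2-enamide | CON(C)C(=O)/C=C/C(C)(C)CCCB1C2CCCC1CCC2 | intermediate
14 | (2E,8E)-N-methoxy-N,4,4,8-tetramethyl-9-(prop-1-en-2-yl)-13-(trimethylsilyl)trideca-2,8-dien-12-ynamide | CON(C)C(=O)/C=C/C(C)(C)CCC/C(C)=C(\CCC#C[Si](C)(C)C)C(C)=C | intermediate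
15 | (2E,8E)-4,4,8-trimethyl-9-(prop-1-en-2-yl)-13-(trimethylsilyl)trideca-2,8-dien-12-ynal | O=C/C=C/C(C)(C)CCC/C(C)=C(\CCC#C[Si](C)(C)C)C(C)=C | intermediate
16 | iminium trifluoroacetate of 15 with (2S,5S)-5-benzyl-2-tert-butyl-3-methylimidazolidin-4-one | O=C1N(C)[C@@H](C(C)(C)C)[N+](=C/C=C/C(C)(C)CCC/C(C)=C(\CCC#C[Si](C)(C)C)C(C)=C)[C@H]1Cc1ccccc1.[O-]C(=O)C(F)(F)F | intermediate
17 | (1S,4aS,8aS)-3,4a,8,8-tetramethyl-4-[4-(trimethylsilyl)but-3-yn-1-yl]-1,2,4a,5,6,7,8,8a-octahydronaphthalene-1-carbaldehyde (trans-fused, CHO cis to H-5) | CC1=C(CCC#C[Si](C)(C)C)[C@@]2(C)CCCC(C)(C)[C@@H]2[C@@H](C=O)C1 | intermediate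
18 | trimethyl{4-[(4aS,8aS)-2,5,5,8a-tetramethyl-3,4,4a,5,6,7,8,8a-octahydronaphthalen-1-yl]but-1-yn-1-yl}silane | CC1=C(CCC#C[Si](C)(C)C)[C@@]2(C)CCCC(C)(C)[C@@H]2CC1 | intermediate
19 | (4aS,8aS)-4-(but-3-yn-1-yl)-3,4a,8,8-tetramethyl-1,2,4a,5,6,7,8,8a-octahydronaphthalene | CC1=C(CCC#C)[C@@]2(C)CCCC(C)(C)[C@@H]2CC1 | intermediate
20 | methyl (2S)-3-hydroxy-2-methylpropanoate | COC(=O)[C@@H](C)CO | starting material
21 | methyl (2S)-3-[(tert-butyldimethylsilyl)oxy]-2-methylpropanoate | COC(=O)[C@@H](C)CO[Si](C)(C)C(C)(C)C | intermediate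
22 | (2S)-3-[(tert-butyldimethylsilyl)oxy]-2-methylpropanal | O=C[C@@H](C)CO[Si](C)(C)C(C)(C)C | intermediate
23 | tert-butyl{[(2R,3E)-4-iodo-2-methylbut-3-en-1-yl]oxy}dimethylsilane | I/C=C/[C@@H](C)CO[Si](C)(C)C(C)(C)C | intermediate
24 | dimethyl{(1E)-2-methyl-4-[(4aS,8aS)-2,5,5,8a-tetramethyl-3,4,4a,5,6,7,8,8a-octahydronaphthalen-1-yl]but-1-en-1-yl}alumane | CC1=C(CC/C(C)=C/[Al](C)C)[C@@]2(C)CCCC(C)(C)[C@@H]2CC1 | intermediate
25 | tert-butyl({(2R,3E,5E)-2,6-dimethyl-8-[(4aS,8aS)-2,5,5,8a-tetramethyl-3,4,4a,5,6,7,8,8a-octahydronaphthalen-1-yl]octa-3,5-dien-1-yl}oxy)dimethylsilane | CC1=C(CC/C(C)=C/C=C/[C@@H](C)CO[Si](C)(C)C(C)(C)C)[C@@]2(C)CCCC(C)(C)[C@@H]2CC1 | intermediate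
26 | (2R,3E,5E)-2,6-dimethyl-8-[(4aS,8aS)-2,5,5,8a-tetramethyl-3,4,4a,5,6,7,8,8a-octahydronaphthalen-1-yl]octa-3,5-dien-1-ol | CC1=C(CC/C(C)=C/C=C/[C@@H](C)CO)[C@@]2(C)CCCC(C)(C)[C@@H]2CC1 | intermediate
27 | (2R,3E,5E)-2,6-dimethyl-8-[(4aS,8aS)-2,5,5,8a-tetramethyl-3,4,4a,5,6,7,8,8a-octahydronaphthalen-1-yl]octa-3,5-dienal | CC1=C(CC/C(C)=C/C=C/[C@@H](C)C=O)[C@@]2(C)CCCC(C)(C)[C@@H]2CC1 | intermediate
28 | (2R,3E,5E)-2,6-dimethyl-8-[(4aS,8aS)-2,5,5,8a-tetramethyl-3,4,4a,5,6,7,8,8a-octahydronaphthalen-1-yl]octa-3,5-dienoic acid | CC1=C(CC/C(C)=C/C=C/[C@@H](C)C(=O)O)[C@@]2(C)CCCC(C)(C)[C@@H]2CC1 | target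

Total step count: 15. Longest linear sequence: 11 steps (from 5 through steps 2–9 and 13–15).

The three steps most likely to fail:

Step 7. The fully substituted diene is twisted and may reach the cisoid geometry too slowly at ambient temperature, so that conversion stalls and an uncatalysed or exo pathway erodes enantio- and diastereoselection. The fallback replaces catalyst control by auxiliary control under Lewis acid activation; it sets out from 15 and comes back at 17. Pinnick oxidation of 15 gives (2E,8E)-4,4,8-trimethyl-9-(prop-1-en-2-yl)-13-(trimethylsilyl)trideca-2,8-dien-12-ynoic acid F1. Its pivaloyl mixed anhydride acylates the lithium salt of (4S)-4-benzyloxazolidin-2-one to give (4S)-4-benzyl-3-[(2E,8E)-4,4,8-trimethyl-9-(prop-1-en-2-yl)-13-(trimethylsilyl)trideca-2,8-dien-12-ynoyl]oxazolidin-2-one F2. Me2AlCl in CH2Cl2 at −30 °C chelates the imide, and the benzyl group covers the same Re face of C5, so the endo cycloaddition should give (4S)-4-benzyl-3-{[(1S,4aS,8aS)-3,4a,8,8-tetramethyl-4-[4-(trimethylsilyl)but-3-yn-1-yl]-1,2,4a,5,6,7,8,8a-octahydronaphthalen-1-yl]carbonyl}oxazolidin-2-one F3. LiBH4 cleaves the auxiliary to {(1S,4aS,8aS)-3,4a,8,8-tetramethyl-4-[4-(trimethylsilyl)but-3-yn-1-yl]-1,2,4a,5,6,7,8,8a-octahydronaphthalen-1-yl}methanol F4, and Dess–Martin oxidation gives 17.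

Step 2. The hindered alkenyl Grignard reagent may only deprotonate the alcohol and then add sluggishly or without regiocontrol, so that the chelate does not form cleanly. The fallback makes the tetrasubstituted alkene by stereoretentive coupling of an enol triflate instead; it sets out from 4 (used as its borane 13) and from 11, and comes back at 14. Knoevenagel condensation of ethyl acetoacetate with acetone (TiCl4, pyridine) gives ethyl 2-acetyl-3-methylbut-2-enoate F5. γ-Deprotonation with LiN(SiMe3)2 and O-sulfonylation of the lithium-chelated dienolate with PhNTf2 should give ethyl (2Z)-2-(prop-1-en-2-yl)-3-{[(trifluoromethyl)sulfonyl]oxy}but-2-enoate F6. i-Bu2AlH reduces the ester to (2Z)-4-hydroxy-3-(prop-1-en-2-yl)but-2-en-2-yl trifluoromethanesulfonate F7, and CBr4/PPh3 gives (2Z)-4-bromo-3-(prop-1-en-2-yl)but-2-en-2-yl trifluoromethanesulfonate F8. Alkylation of 11 with F8 at −78 °C gives (2E)-3-(prop-1-en-2-yl)-7-(trimethylsilyl)hept-2-en-6-yn-2-yl trifluoromethanesulfonate F9, and B-alkyl Suzuki coupling of F9 with 13 under the conditions of step 5 gives 14.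

Step 8. The secondary alkyl–metal intermediate may undergo β-hydride elimination to ring B dienes, or CO extrusion may stall at the hindered aldehyde. The fallback removes the carbon by radical decarboxylation; it sets out from 17 and comes back at 18. Pinnick oxidation gives (1S,4aS,8aS)-3,4a,8,8-tetramethyl-4-[4-(trimethylsilyl)but-3-yn-1-yl]-1,2,4a,5,6,7,8,8a-octahydronaphthalene-1-carboxylic acid F10. N-Hydroxyphthalimide, N,N'-diisopropylcarbodiimide and DMAP give 1,3-dioxoisoindolin-2-yl (1S,4aS,8aS)-3,4a,8,8-tetramethyl-4-[4-(trimethylsilyl)but-3-yn-1-yl]-1,2,4a,5,6,7,8,8a-octahydronaphthalene-1-carboxylate F11. Reductive decarboxylation with NiCl2·6H2O/4,4'-di-tert-butyl-2,2'-bipyridine, Zn and PhSiH3 should replace the ester by hydrogen and give 18.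

Further compounds
F1 | step 7 | (2E,8E)-4,4,8-trimethyl-9-(prop-1-en-2-yl)-13-(trimethylsilyl)trideca-2,8-dien-12-ynoic acid | OC(=O)/C=C/C(C)(C)CCC/C(C)=C(\CCC#C[Si](C)(C)C)C(C)=C
F2 | step 7 | (4S)-4-benzyl-3-[(2E,8E)-4,4,8-trimethyl-9-(prop-1-en-2-yl)-13-(trimethylsilyl)trideca-2,8-dien-12-ynoyl]oxazolidin-2-one | O=C(/C=C/C(C)(C)CCC/C(C)=C(\CCC#C[Si](C)(C)C)C(C)=C)N1[C@@H](Cc2ccccc2)COC1=O
F3 | step 7 | (4S)-4-benzyl-3-{[(1S,4aS,8aS)-3,4a,8,8-tetramethyl-4-[4-(trimethylsilyl)but-3-yn-1-yl]-1,2,4a,5,6,7,8,8a-octahydronaphthalen-1-yl]carbonyl}oxazolidin-2-one | CC1=C(CCC#C[Si](C)(C)C)[C@@]2(C)CCCC(C)(C)[C@@H]2[C@@H](C(=O)N2[C@@H](Cc3ccccc3)COC2=O)C1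
F4 | step 7 | {(1S,4aS,8aS)-3,4a,8,8-tetramethyl-4-[4-(trimethylsilyl)but-3-yn-1-yl]-1,2,4a,5,6,7,8,8a-octahydronaphthalen-1-yl}methanol | CC1=C(CCC#C[Si](C)(C)C)[C@@]2(C)CCCC(C)(C)[C@@H]2[C@@H](CO)C1
F5 | step 2 | ethyl 2-acetyl-3-methylbut-2-enoate | CCOC(=O)C(C(C)=O)=C(C)C
F6 | step 2 | ethyl (2Z)-2-(prop-1-en-2-yl)-3-{[(trifluoromethyl)sulfonyl]oxy}but-2-enoate | CCOC(=O)/C(C(C)=C)=C(/C)OS(=O)(=O)C(F)(F)F
F7 | step 2 | (2Z)-4-hydroxy-3-(prop-1-en-2-yl)but-2-en-2-yl trifluoromethanesulfonate | OC/C(C(C)=C)=C(/C)OS(=O)(=O)C(F)(F)F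
F8 | step 2 | (2Z)-4-bromo-3-(prop-1-en-2-yl)but-2-en-2-yl trifluoromethanesulfonate | BrC/C(C(C)=C)=C(/C)OS(=O)(=O)C(F)(F)F
F9 | step 2 | (2E)-3-(prop-1-en-2-yl)-7-(trimethylsilyl)hept-2-en-6-yn-2-yl trifluoromethanesulfonate | C[Si](C)(C)C#CCC/C(C(C)=C)=C(/C)OS(=O)(=O)C(F)(F)F
F10 | step 8 | (1S,4aS,8aS)-3,4a,8,8-tetramethyl-4-[4-(trimethylsilyl)but-3-yn-1-yl]-1,2,4a,5,6,7,8,8a-octahydronaphthalene-1-carboxylic acid | CC1=C(CCC#C[Si](C)(C)C)[C@@]2(C)CCCC(C)(C)[C@@H]2[C@@H](C(O)=O)C1
F11 | step 8 | 1,3-dioxoisoindolin-2-yl (1S,4aS,8aS)-3,4a,8,8-tetramethyl-4-[4-(trimethylsilyl)but-3-yn-1-yl]-1,2,4a,5,6,7,8,8a-octahydronaphthalene-1-carboxylate | CC1=C(CCC#C[Si](C)(C)C)[C@@]2(C)CCCC(C)(C)[C@@H]2[C@@H](C(=O)ON2C(=O)c3ccccc3C2=O)C1
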